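## Retrosynthetic overview

1. Target ⇐ removal of two ester groups and one silyl ether; C8=CH2 from a C8 ketone (methylenation) and the 13E enoate from a C13 methyl ketone (Horner–Wadsworth–Emmons).
2. C8/C13 diketone ⇐ bicyclic C9=C10 enone: cuprate methylation at C10 (sets the cis ring fusion), then Michael addition of the C8–C9 silyl enol ether to methyl vinyl ketone (sets C9).
3. Bicyclic enone ⇐ ring A closed by the new step, a copper-hydride-triggered lactone-enolate Claisen ring contraction of an unsaturated δ-lactone (forms C4–C5, sets C4 and C5, carries the C2 oxygen).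
4. δ-Lactone ⇐ ring-closing metathesis of a methacrylate ⇐ Brown syn-alkoxyallylboration of a cyclohexenecarbaldehyde (only source of absolute configuration).
5. Ring order: ring B is bought (1,4-dioxaspiro[4.5]decan-7-one), the δ-lactone is built on it, ring A is formed last from the lactone.

Assumption: the SMILES is taken literally, i.e. a cis-fused decalin (5β-H and 10β-CH3 on the same face) with 2β-OH, 4α-CO2H, 4β-CH3, 9β side chain and 13E, which is (2S,4R,5S,9S,10R) in labdane numbering; bicyclic intermediates are named as decalins with ring carbons numbered as labdane C1–C10, β being the face of the C10 methyl.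

## Route

Step 1
Reactants: 1 1,4-dioxaspiro[4.5]decan-7-one
Product: 3 1,4-dioxaspiro[4.5]dec-7-en-7-yl trifluoromethanesulfonate, via lithium enolate 2 (not isolated)
Conditions: LiN(iPr)2, THF, −78 °C; PhNTf2, −78 °C to rt
Reagents that add atoms: N-phenyl-bis(trifluoromethanesulfonimide) O=S(=O)(N(c1ccccc1)S(=O)(=O)C(F)(F)F)C(F)(F)F
Why: Kinetic deprotonation takes the α-CH2 remote from the ketal and O-triflation of the enolate (enol triflate formation) fixes the ring B double bond away from the ketal.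

Step 2
Reactants: 3 1,4-dioxaspiro[4.5]dec-7-en-7-yl trifluoromethanesulfonate
Product: 4 1,4-dioxaspiro[4.5]dec-7-ene-7-carbaldehyde
Conditions: Pd(OAc)2 (3 mol %), Ph2P(CH2)3PPh2, CO (1 atm), Et3SiH, Et3N, DMF, 70 °C
Reagents that add atoms: carbon monoxide [C-]#[O+]
Why: Palladium-catalysed reductive carbonylation (formylation) of an enol triflate: oxidative addition to zerovalent palladium, CO insertion and hydride transfer from the silane give the conjugated aldehyde and leave the ketal alone.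

Step 3
Reactants: 4 1,4-dioxaspiro[4.5]dec-7-ene-7-carbaldehyde
Product: 6 (1R,2R)-1-(1,4-dioxaspiro[4.5]dec-7-en-7-yl)-2-(methoxymethoxy)but-3-en-1-ol, via borinate ester 5 (not isolated)
Conditions: CH2=CHCH2OCH2OMe, sec-BuLi, THF, −78 °C; (−)-B-methoxydiisopinocampheylborane; BF3·OEt2; 4, −78 °C; then NaOH, H2O2, 0 °C to rt
Reagents that add atoms: allyl methoxymethyl ether (3-(methoxymethoxy)prop-1-ene) C=CCOCOC
Why: Brown asymmetric (Z)-γ-alkoxyallylboration through a closed chair transition state adds 1,2 to the si face of the enal and the Z geometry gives the syn 1,2-diol monoether, so the carbinol carbon (future C1) and the MOM-bearing carbon (future C2, kept to the end) are set R,R.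

Step 4
Reactants: 6 (1R,2R)-1-(1,4-dioxaspiro[4.5]dec-7-en-7-yl)-2-(methoxymethoxy)but-3-en-1-ol
Product: 7 (1R,2R)-1-(1,4-dioxaspiro[4.5]dec-7-en-7-yl)-2-(methoxymethoxy)but-3-en-1-yl 2-methylprop-2-enoate
Conditions: CH2=C(Me)COCl, Et3N, DMAP (cat.), CH2Cl2, 0 °C
Reagents that add atoms: methacryloyl chloride CC(=C)C(=O)Cl
Why: DMAP-catalysed acylation of the secondary allylic alcohol installs the methacrylate that supplies C4, its methyl and the future carboxyl carbon.

Step 5
Reactants: 7 (1R,2R)-1-(1,4-dioxaspiro[4.5]dec-7-en-7-yl)-2-(methoxymethoxy)but-3-en-1-yl 2-methylprop-2-enoate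
Product: 8 (5R,6R)-6-(1,4-dioxaspiro[4.5]dec-7-en-7-yl)-5-(methoxymethoxy)-3-methyl-5,6-dihydro-2H-pyran-2-one
Conditions: second-generation Grubbs catalyst RuCl2(=CHPh)(PCy3)(H2IMes) (5 mol %), CH2Cl2, 40 °C
Reagents that add atoms: none
Why: Ring-closing metathesis between the terminal vinyl group and the methacrylate gives the six-membered α-methyl unsaturated lactone with loss of ethene, the trisubstituted ring B alkene being inert and no stereocentre being touched.

Step 6
Reactants: 8 (5R,6R)-6-(1,4-dioxaspiro[4.5]dec-7-en-7-yl)-5-(methoxymethoxy)-3-methyl-5,6-dihydro-2H-pyran-2-one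
Product: 11 8,8-ethylenedioxy-2β-(methoxymethoxy)-4β-methyl-5βH-decal-1(10)-ene-4α-carboxylic acid, via silyl ketene acetal 9 (not isolated), via silyl ester 10 (not isolated)
Conditions: [(Ph3P)CuH]6 (3 mol %), MeSiH(OEt)2 (1.3 equiv), toluene, 0 °C to rt; then 110 °C, 6 h; then MeOH/H2O
Reagents that add atoms: none
Why: Proposed new method: a monovalent copper hydride delivers hydride to the β-carbon of the 2-methyl-2-enoate unit of the lactone (1,4-reduction), σ-bond metathesis of the copper enolate with the silane gives the ring-locked silyl ketene acetal 9 and regenerates the hydride, and on heating the O–C=C(Me) unit can reach the cyclohexenyl CH only through the single boat transition state bridged by the two lactone carbons, so the [3,3] shift forms C4–C5 and ring A with transfer of chirality from the carbinol carbon (CO2Si at C4 trans to the C2 oxygen, C4 methyl and C5–H cis to it, new C1=C10 alkene); the closest known reactions are the lactone-enolate Ireland–Claisen ring contraction run with amide base and silyl chloride and the reductive Ireland–Claisen rearrangement of acyclic allyl acrylates under rhodium or copper hydride catalysis.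

Step 7
Reactants: 11 8,8-ethylenedioxy-2β-(methoxymethoxy)-4β-methyl-5βH-decal-1(10)-ene-4α-carboxylic acid
Product: 12 2-(trimethylsilyl)ethyl 8,8-ethylenedioxy-2β-(methoxymethoxy)-4β-methyl-5βH-decal-1(10)-ene-4α-carboxylate
Conditions: Me3SiCH2CH2OH, PPh3, iPrO2CN=NCO2iPr, THF, 0 °C to rt
Reagents that add atoms: 2-(trimethylsilyl)ethanol C[Si](C)(C)CCO
Why: Mitsunobu esterification (carboxylate SN2 on the activated primary alcohol) works for the hindered tertiary acid and gives a fluoride-cleavable ester that prevents acid-induced lactonisation in the next step.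

Step 8
Reactants: 12 2-(trimethylsilyl)ethyl 8,8-ethylenedioxy-2β-(methoxymethoxy)-4β-methyl-5βH-decal-1(10)-ene-4α-carboxylate
Product: 15 2-(trimethylsilyl)ethyl 2β-hydroxy-4β-methyl-8-oxo-5βH-decal-9(10)-ene-4α-carboxylate, via deconjugated ketone 13 (not isolated), via conjugated enone ether 14 (not isolated)
Conditions: 2 M aq. HCl, THF, 45 °C
Reagents that add atoms: water O
Why: Acid hydrolysis of the ketal, acid-catalysed migration of the β,γ double bond into conjugation (C9=C10) and hydrolysis of the MOM acetal occur in one pot, and C5 keeps its configuration because only that epimer has the C2 oxygen and the C4 methyl both equatorial.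

Step 9
Reactants: 15 2-(trimethylsilyl)ethyl 2β-hydroxy-4β-methyl-8-oxo-5βH-decal-9(10)-ene-4α-carboxylate
Product: 16 2-(trimethylsilyl)ethyl 2β-(tert-butyldimethylsilyloxy)-4β-methyl-8-oxo-5βH-decal-9(10)-ene-4α-carboxylate
Conditions: tBuMe2SiCl, imidazole, DMF, rt
Reagents that add atoms: tert-butyldimethylsilyl chloride CC(C)(C)[Si](C)(C)Cl
Why: Standard silylation of the unhindered equatorial secondary alcohol protects it through the basic and Lewis-acidic steps that follow.

Step 10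
Reactants: 16 2-(trimethylsilyl)ethyl 2β-(tert-butyldimethylsilyloxy)-4β-methyl-8-oxo-5βH-decal-9(10)-ene-4α-carboxylate
Product: 17 2-(trimethylsilyl)ethyl 2β-(tert-butyldimethylsilyloxy)-4β,10β-dimethyl-8-(trimethylsilyloxy)-5βH-decal-8-ene-4α-carboxylate
Conditions: MeLi (2.4 equiv), CuI (1.2 equiv), Et2O, 0 °C; then Me3SiCl, 16, THF, −78 °C; Et3N, pentane work-up
Reagents that add atoms: methyllithium [Li]C; chlorotrimethylsilane C[Si](C)(C)Cl
Why: Chlorosilane-accelerated 1,4-addition of a Gilman cuprate to the bicyclic enone puts the methyl on C10 from the β face (axial on the enone ring, the α face being shielded by the axial C4 ester), the classical octalone outcome that gives the cis-fused decalin with the C10 methyl cis to H5, and the enolate is trapped regiospecifically as the C8–C9 silyl enol ether.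

Step 11
Reactants: 17 2-(trimethylsilyl)ethyl 2β-(tert-butyldimethylsilyloxy)-4β,10β-dimethyl-8-(trimethylsilyloxy)-5βH-decal-8-ene-4α-carboxylate
Product: 18 2-(trimethylsilyl)ethyl 2β-(tert-butyldimethylsilyloxy)-4β,10β-dimethyl-8-oxo-9β-(3-oxobutyl)-5βH-decalin-4α-carboxylate
Conditions: CH2=CHCOMe, BF3·OEt2, iPrOH, CH2Cl2, −78 to −20 °C
Reagents that add atoms: methyl vinyl ketone (but-3-en-2-one) CC(=O)C=C
Why: Mukaiyama–Michael addition of the regiodefined silyl enol ether to the BF3-activated enone attacks C9 from the β face (the α face is blocked by the axial C5–C4 bond of the folded cis-decalin) and gives the equatorial 9β side chain, which is also the thermodynamic epimer.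

Step 12
Reactants: 18 2-(trimethylsilyl)ethyl 2β-(tert-butyldimethylsilyloxy)-4β,10β-dimethyl-8-oxo-9β-(3-oxobutyl)-5βH-decalin-4α-carboxylate
Product: 19 2-(trimethylsilyl)ethyl 2β-(tert-butyldimethylsilyloxy)-9β-[(3E)-5-ethoxy-3-methyl-5-oxopent-3-en-1-yl]-4β,10β-dimethyl-8-oxo-5βH-decalin-4α-carboxylate
Conditions: (EtO)2P(O)CH2CO2Et, NaH, THF, 0 to 45 °C
Reagents that add atoms: triethyl phosphonoacetate CCOC(=O)CP(=O)(OCC)OCC
Why: Horner–Wadsworth–Emmons olefination is chemoselective for the unhindered methyl ketone over the congested C8 ketone and favours the E trisubstituted enoate (about 6:1, minor Z isomer removed by chromatography).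

Step 13
Reactants: 19 2-(trimethylsilyl)ethyl 2β-(tert-butyldimethylsilyloxy)-9β-[(3E)-5-ethoxy-3-methyl-5-oxopent-3-en-1-yl]-4β,10β-dimethyl-8-oxo-5βH-decalin-4α-carboxylate
Product: 20 2-(trimethylsilyl)ethyl 2β-(tert-butyldimethylsilyloxy)-9β-[(3E)-5-ethoxy-3-methyl-5-oxopent-3-en-1-yl]-4β,10β-dimethyl-8-methylidene-5βH-decalin-4α-carboxylate
Conditions: Zn, CH2Br2, TiCl4, THF, 0 °C (reagent pre-formed); then 19, CH2Cl2, rt
Reagents that add atoms: dibromomethane BrCBr
Why: Takai–Lombardo methylenation with a non-basic gem-dizinc/titanium reagent converts the hindered enolisable C8 ketone into the exocyclic methylene without epimerising C9 or touching the esters.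

Step 14
Reactants: 20 2-(trimethylsilyl)ethyl 2β-(tert-butyldimethylsilyloxy)-9β-[(3E)-5-ethoxy-3-methyl-5-oxopent-3-en-1-yl]-4β,10β-dimethyl-8-methylidene-5βH-decalin-4α-carboxylate
Product: 21 9β-[(3E)-5-ethoxy-3-methyl-5-oxopent-3-en-1-yl]-2β-hydroxy-4β,10β-dimethyl-8-methylidene-5βH-decalin-4α-carboxylic acid
Conditions: Bu4NF, THF, rt to 40 °C; aq. NH4Cl
Reagents that add atoms: none
Why: Fluoride attacks silicon, so the 2-(trimethylsilyl)ethyl ester fragments (β-elimination to ethene) and the silyl ether is cleaved while the alkenes and the ethyl ester stay intact.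

Step 15
Reactants: 21 9β-[(3E)-5-ethoxy-3-methyl-5-oxopent-3-en-1-yl]-2β-hydroxy-4β,10β-dimethyl-8-methylidene-5βH-decalin-4α-carboxylic acid
Product: 22 (1R,3S,4aR,5S,8aS)-5-[(3E)-4-carboxy-3-methylbut-3-en-1-yl]-3-hydroxy-1,4a-dimethyl-6-methylidenedecahydronaphthalene-1-carboxylic acid
Conditions: LiOH, THF/MeOH/H2O, 45 °C; then dilute HCl, 0 °C, pH 3
Reagents that add atoms: lithium hydroxide [Li+].[OH-]
Why: Saponification of the unhindered conjugated ethyl ester and mild acidification give the diacid without moving the exocyclic or the 13E double bond.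

## Compound list

1 | 1,4-dioxaspiro[4.5]decan-7-one | O=C1CCCC2(C1)OCCO2 | starting material
2 | lithium 1,4-dioxaspiro[4.5]dec-7-en-7-olate | [Li]OC1=CCCC2(C1)OCCO2 | intermediate
3 | 1,4-dioxaspiro[4.5]dec-7-en-7-yl trifluoromethanesulfonate | O=S(=O)(OC1=CCCC2(C1)OCCO2)C(F)(F)F | intermediate
4 | 1,4-dioxaspiro[4.5]dec-7-ene-7-carbaldehyde | O=CC1=CCCC2(C1)OCCO2 | intermediate
5 | (1R,2R)-1-(1,4-dioxaspiro[4.5]dec-7-en-7-yl)-2-(methoxymethoxy)but-3-en-1-yl diisopinocampheylborinate | C=C[C@@H](OCOC)[C@H](OB([C@@H]1C[C@@H]2C[C@H]([C@H]1C)C2(C)C)[C@@H]1C[C@@H]2C[C@H]([C@H]1C)C2(C)C)C1=CCCC2(C1)OCCO2 | intermediate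
6 | (1R,2R)-1-(1,4-dioxaspiro[4.5]dec-7-en-7-yl)-2-(methoxymethoxy)but-3-en-1-ol | C=C[C@@H](OCOC)[C@H](O)C1=CCCC2(C1)OCCO2 | intermediate
7 | (1R,2R)-1-(1,4-dioxaspiro[4.5]dec-7-en-7-yl)-2-(methoxymethoxy)but-3-en-1-yl 2-methylprop-2-enoate | C=C[C@@H](OCOC)[C@H](OC(=O)C(C)=C)C1=CCCC2(C1)OCCO2 | intermediate
8 | (5R,6R)-6-(1,4-dioxaspiro[4.5]dec-7-en-7-yl)-5-(methoxymethoxy)-3-methyl-5,6-dihydro-2H-pyran-2-one | CC1=C[C@@H](OCOC)[C@H](OC1=O)C1=CCCC2(C1)OCCO2 | intermediate
9 | (2R,3R)-6-[diethoxy(methyl)silyl]oxy-2-(1,4-dioxaspiro[4.5]dec-7-en-7-yl)-3-(methoxymethoxy)-5-methyl-3,4-dihydro-2H-pyran | CC1=C(O[Si](C)(OCC)OCC)O[C@H](C2=CCCC3(C2)OCCO3)[C@H](OCOC)C1 | intermediate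
10 | diethoxy(methyl)silyl 8,8-ethylenedioxy-2β-(methoxymethoxy)-4β-methyl-5βH-decal-1(10)-ene-4α-carboxylate | O1CCOC12CC[C@H]3C(=C[C@H](OCOC)C[C@@]3(C)C(=O)O[Si](C)(OCC)OCC)C2 | intermediate
11 | 8,8-ethylenedioxy-2β-(methoxymethoxy)-4β-methyl-5βH-decal-1(10)-ene-4α-carboxylic acid | O1CCOC12CC[C@H]3C(=C[C@H](OCOC)C[C@@]3(C)C(=O)O)C2 | intermediate
12 | 2-(trimethylsilyl)ethyl 8,8-ethylenedioxy-2β-(methoxymethoxy)-4β-methyl-5βH-decal-1(10)-ene-4α-carboxylate | O1CCOC12CC[C@H]3C(=C[C@H](OCOC)C[C@@]3(C)C(=O)OCC[Si](C)(C)C)C2 | intermediate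
13 | 2-(trimethylsilyl)ethyl 2β-(methoxymethoxy)-4β-methyl-8-oxo-5βH-decal-1(10)-ene-4α-carboxylate | O=C1CC[C@H]2C(=C[C@H](OCOC)C[C@@]2(C)C(=O)OCC[Si](C)(C)C)C1 | intermediate
14 | 2-(trimethylsilyl)ethyl 2β-(methoxymethoxy)-4β-methyl-8-oxo-5βH-decal-9(10)-ene-4α-carboxylate | O=C1CC[C@H]2C(=C1)C[C@H](OCOC)C[C@@]2(C)C(=O)OCC[Si](C)(C)C | intermediate
15 | 2-(trimethylsilyl)ethyl 2β-hydroxy-4β-methyl-8-oxo-5βH-decal-9(10)-ene-4α-carboxylate | O=C1CC[C@H]2C(=C1)C[C@H](O)C[C@@]2(C)C(=O)OCC[Si](C)(C)C | intermediate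
16 | 2-(trimethylsilyl)ethyl 2β-(tert-butyldimethylsilyloxy)-4β-methyl-8-oxo-5βH-decal-9(10)-ene-4α-carboxylate | O=C1CC[C@H]2C(=C1)C[C@H](O[Si](C)(C)C(C)(C)C)C[C@@]2(C)C(=O)OCC[Si](C)(C)C | intermediate
17 | 2-(trimethylsilyl)ethyl 2β-(tert-butyldimethylsilyloxy)-4β,10β-dimethyl-8-(trimethylsilyloxy)-5βH-decal-8-ene-4α-carboxylate (cis-fused) | C[Si](C)(C)OC1=C[C@@]2(C)C[C@H](O[Si](C)(C)C(C)(C)C)C[C@@](C)(C(=O)OCC[Si](C)(C)C)[C@H]2CC1 | intermediate
18 | 2-(trimethylsilyl)ethyl 2β-(tert-butyldimethylsilyloxy)-4β,10β-dimethyl-8-oxo-9β-(3-oxobutyl)-5βH-decalin-4α-carboxylate | O=C1CC[C@H]2[C@](C)(C[C@H](O[Si](C)(C)C(C)(C)C)C[C@@]2(C)C(=O)OCC[Si](C)(C)C)[C@H]1CCC(C)=O | intermediate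
19 | 2-(trimethylsilyl)ethyl 2β-(tert-butyldimethylsilyloxy)-9β-[(3E)-5-ethoxy-3-methyl-5-oxopent-3-en-1-yl]-4β,10β-dimethyl-8-oxo-5βH-decalin-4α-carboxylate | O=C1CC[C@H]2[C@](C)(C[C@H](O[Si](C)(C)C(C)(C)C)C[C@@]2(C)C(=O)OCC[Si](C)(C)C)[C@H]1CC/C(C)=C/C(=O)OCC | intermediate
20 | 2-(trimethylsilyl)ethyl 2β-(tert-butyldimethylsilyloxy)-9β-[(3E)-5-ethoxy-3-methyl-5-oxopent-3-en-1-yl]-4β,10β-dimethyl-8-methylidene-5βH-decalin-4α-carboxylate | C=C1CC[C@H]2[C@](C)(C[C@H](O[Si](C)(C)C(C)(C)C)C[C@@]2(C)C(=O)OCC[Si](C)(C)C)[C@H]1CC/C(C)=C/C(=O)OCC | intermediate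
21 | 9β-[(3E)-5-ethoxy-3-methyl-5-oxopent-3-en-1-yl]-2β-hydroxy-4β,10β-dimethyl-8-methylidene-5βH-decalin-4α-carboxylic acid | C=C1CC[C@H]2[C@](C)(C[C@H](O)C[C@@]2(C)C(=O)O)[C@H]1CC/C(C)=C/C(=O)OCC | intermediate
22 | (1R,3S,4aR,5S,8aS)-5-[(3E)-4-carboxy-3-methylbut-3-en-1-yl]-3-hydroxy-1,4a-dimethyl-6-methylidenedecahydronaphthalene-1-carboxylic acid (CNP0086784.2) | C=C1CC[C@H]2[C@](C)(C[C@H](O)C[C@@]2(C)C(=O)O)[C@H]1CC/C(C)=C/C(=O)O | target

## Step count and risks

Total step count: 15. Longest linear sequence: 15 steps (fully linear from 1).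

The three steps most likely to fail:

Step 6 (the proposed reductive Claisen ring contraction). The copper enolate may not be silylated cleanly, or the mixed alkoxysilyl ketene acetal may not rearrange. The fallback sets out from 8 and comes back at 11 using known chemistry. Conjugate reduction of 8 with stoichiometric [(Ph3P)CuH]6 in wet benzene gives the saturated lactone F1 (both epimers at the methyl-bearing carbon). LiN(iPr)2 and Me3SiCl/Et3N in THF at −78 °C convert it into the cyclic trimethylsilyl ketene acetal F2. Heating in toluene at 105 °C effects the lactone-enolate Ireland–Claisen ring contraction through the same boat transition state to the trimethylsilyl ester F3, and aqueous work-up returns acid 11.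

Step 11 (Lewis-acid Michael addition at the congested C9 next to the quaternary C10). The fallback sets out from 17 and comes back at 18 by enolate alkylation instead of Michael addition. MeLi in THF cleaves the silyl enol ether to the lithium enolate F4. This is alkylated with 1,3-dichlorobut-2-ene (Wichterle reagent) in THF/DMPU to the vinyl chloride F5 (E/Z mixture at the chloroalkene). Hydrolysis of the vinyl chloride with Hg(OCOCF3)2 in MeNO2 followed by water gives diketone 18.

Step 12 (E/Z control and discrimination between two ketones). The fallback sets out from 17 and comes back at 20, replacing the olefination by a stereospecific carbometalation. Mukaiyama–Michael addition of 17 to acrolein (BF3·OEt2, iPrOH) gives the keto aldehyde F6. Ohira–Bestmann homologation (dimethyl (1-diazo-2-oxopropyl)phosphonate, K2CO3, MeOH) gives the terminal alkyne F7. Takai–Lombardo methylenation (Zn, CH2Br2, TiCl4) gives the methylene alkyne F8. Negishi zirconium-catalysed syn-methylalumination (AlMe3, Cp2ZrCl2 cat., CH2Cl2) gives the (E)-alkenylalane F9, and its reaction with ClCO2Et places the ester with retention and returns 20 as a single E isomer.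

Further compounds
F1 | step 6 | (5R,6R)-6-(1,4-dioxaspiro[4.5]dec-7-en-7-yl)-5-(methoxymethoxy)-3-methyltetrahydro-2H-pyran-2-one (both C3 epimers) | CC1C[C@@H](OCOC)[C@H](OC1=O)C1=CCCC2(C1)OCCO2
F2 | step 6 | (2R,3R)-2-(1,4-dioxaspiro[4.5]dec-7-en-7-yl)-3-(methoxymethoxy)-5-methyl-6-(trimethylsilyloxy)-3,4-dihydro-2H-pyran | CC1=C(O[Si](C)(C)C)O[C@H](C2=CCCC3(C2)OCCO3)[C@H](OCOC)C1
F3 | step 6 | trimethylsilyl 8,8-ethylenedioxy-2β-(methoxymethoxy)-4β-methyl-5βH-decal-1(10)-ene-4α-carboxylate | O1CCOC12CC[C@H]3C(=C[C@H](OCOC)C[C@@]3(C)C(=O)O[Si](C)(C)C)C2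
F4 | step 11 | lithium C8–C9 enolate of 2-(trimethylsilyl)ethyl 2β-(tert-butyldimethylsilyloxy)-4β,10β-dimethyl-8-oxo-5βH-decalin-4α-carboxylate | [Li]OC1=C[C@@]2(C)C[C@H](O[Si](C)(C)C(C)(C)C)C[C@@](C)(C(=O)OCC[Si](C)(C)C)[C@H]2CC1
F5 | step 11 | 2-(trimethylsilyl)ethyl 2β-(tert-butyldimethylsilyloxy)-9β-(3-chlorobut-2-en-1-yl)-4β,10β-dimethyl-8-oxo-5βH-decalin-4α-carboxylate (E/Z mixture) | O=C1CC[C@H]2[C@](C)(C[C@H](O[Si](C)(C)C(C)(C)C)C[C@@]2(C)C(=O)OCC[Si](C)(C)C)[C@H]1CC=C(C)Cl
F6 | step 12 | 2-(trimethylsilyl)ethyl 2β-(tert-butyldimethylsilyloxy)-4β,10β-dimethyl-8-oxo-9β-(3-oxopropyl)-5βH-decalin-4α-carboxylate | O=C1CC[C@H]2[C@](C)(C[C@H](O[Si](C)(C)C(C)(C)C)C[C@@]2(C)C(=O)OCC[Si](C)(C)C)[C@H]1CCC=O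
F7 | step 12 | 2-(trimethylsilyl)ethyl 9β-(but-3-yn-1-yl)-2β-(tert-butyldimethylsilyloxy)-4β,10β-dimethyl-8-oxo-5βH-decalin-4α-carboxylate | O=C1CC[C@H]2[C@](C)(C[C@H](O[Si](C)(C)C(C)(C)C)C[C@@]2(C)C(=O)OCC[Si](C)(C)C)[C@H]1CCC#C
F8 | step 12 | 2-(trimethylsilyl)ethyl 9β-(but-3-yn-1-yl)-2β-(tert-butyldimethylsilyloxy)-4β,10β-dimethyl-8-methylidene-5βH-decalin-4α-carboxylate | C=C1CC[C@H]2[C@](C)(C[C@H](O[Si](C)(C)C(C)(C)C)C[C@@]2(C)C(=O)OCC[Si](C)(C)C)[C@H]1CCC#C
F9 | step 12 | 2-(trimethylsilyl)ethyl 2β-(tert-butyldimethylsilyloxy)-9β-[(3E)-4-(dimethylalumanyl)-3-methylbut-3-en-1-yl]-4β,10β-dimethyl-8-methylidene-5βH-decalin-4α-carboxylate | C=C1CC[C@H]2[C@](C)(C[C@H](O[Si](C)(C)C(C)(C)C)C[C@@]2(C)C(=O)OCC[Si](C)(C)C)[C@H]1CC/C(C)=C/[Al](C)C
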